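**Plan**
- Retrosynthesis: cut the C15–O ester bond (ferulate), then C8–C17 (methyl from an enol triflate), then C5–C10 and C6–C7 together. This opens rings A and B to an acyclic (E)-1-nitrodeca-1,7,9-triene, which is cut further at C9–C11, C10–C20 and C1–C2.
- Enabling feature: in cyclohexene ring B the C7=C8 bond lies next to the ring fusion. C7–C8–C9–C10 can therefore come from a 2-silyloxydiene (oxygen on C8) and C5–C6 from a dienophile, with the ring A chain C1–C2–C3–C4 as a four-atom tether.
- Helpers: a nitro group on C6 activates the dienophile and is later lost as nitrite; the C8 oxygen ends as the triflate that is exchanged for C17.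
- Forward: vinylogous aldol (C1–C2), alkylation with a citronellol-derived iodide (C9–C11), (Z)-enol tosylate/methyl coupling (C10–C20, fixes (E)-C9=C10), ester to methyl ketone, nitration of the vinyl group. Rings A and B then close in one operation, followed by conjugate reduction/triflation, methyl coupling and esterification.
- Stereochemistry: C13 from (R)-citronellol; C2 from a Ti/BINOL-catalysed aldol; C5 and C10 from C2 (equatorial OTBS in the chair tether), the (E)-diene and the endo transition state; C9 by protonation/equilibration next to the C8 ketone.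

Key step: step 12

Remark: labdane numbering (C1–C20) is used for atoms throughout; in step 5 (R)-BINOL is assumed to direct attack to the Re face of aldehyde 6 (giving the 5S carbinol), and the antipodal ligand would be used if the sense proved opposite.

**Step 1**
Reactants: 1 (R)-citronellol
Product: 2 (R)-tert-butyl[(3,7-dimethyloct-6-en-1-yl)oxy]dimethylsilane
Conditions: TBSCl, imidazole, CH2Cl2, 0 °C → rt
Reagents that add atoms: tert-butyldimethylsilyl chloride, CC(C)(C)[Si](C)(C)Cl
Why: Standard silylation of a primary alcohol; the future C13 stereocentre is taken unchanged from the chiral pool.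

**Step 2**
Reactants: 2 (R)-tert-butyl[(3,7-dimethyloct-6-en-1-yl)oxy]dimethylsilane
Product: 3 (R)-6-(tert-butyldimethylsilyloxy)-4-methylhexanoic acid
Conditions: RuCl3 (cat.), NaIO4, MeCN/EtOAc/H2O, 0 °C → rt
Reagents that add atoms: sodium periodate, [Na+].[O-]I(=O)(=O)=O; water, O
Why: Oxidative cleavage of the trisubstituted alkene by catalytic RuO4 should give the acid and acetone; the stereocentre is remote.

**Step 3**
Reactants: 3 (R)-6-(tert-butyldimethylsilyloxy)-4-methylhexanoic acid
Product: 4 (S)-tert-butyl[(5-iodo-3-methylpentyl)oxy]dimethylsilane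
Conditions: PhI(OAc)2, I2, hν, cyclohexane, reflux
Reagents that add atoms: iodine, II
Why: Hunsdiecker-type radical iododecarboxylation through an acyl hypoiodite converts the primary acid into the primary iodide (future C11); the descriptor changes only through CIP priorities.

**Step 4**
Reactants: 5 methyl 3,3-dimethylpent-4-enoate
Product: 6 3,3-dimethylpent-4-enal
Conditions: i-Bu2AlH, CH2Cl2, −78 °C; aq. potassium sodium tartrate
Reagents that add atoms: none
Why: Partial reduction of the ester stops at the tetrahedral aluminate at low temperature; the volatile aldehyde would be used as a solution.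

**Step 5**
Reactants: 6 3,3-dimethylpent-4-enal; 7 1-methoxy-1,3-bis(trimethylsilyloxy)buta-1,3-diene
Product: 9 methyl (5S)-5-hydroxy-7,7-dimethyl-3-oxonon-8-enoate, via bis-silyl aldol adduct 8 (not isolated)
Conditions: Ti(OiPr)4 (cat.), (R)-BINOL (cat.), 4 Å MS, THF, −78 °C → rt; then TFA, THF/H2O, 0 °C
Reagents that add atoms: none
Why: Catalytic asymmetric vinylogous Mukaiyama aldol addition in which the diene terminus attacks the Re face of the Ti/BINOL-bound aldehyde, setting the C2 carbinol (5S in this ester) and forming C1–C2; acid removes both trimethylsilyl groups.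

**Step 6**
Reactants: 9 methyl (5S)-5-hydroxy-7,7-dimethyl-3-oxonon-8-enoate
Product: 10 methyl (5S)-5-(tert-butyldimethylsilyloxy)-7,7-dimethyl-3-oxonon-8-enoate
Conditions: TBSCl, imidazole, DMF, rt
Reagents that add atoms: tert-butyldimethylsilyl chloride, CC(C)(C)[Si](C)(C)Cl
Why: Silylation of the secondary alcohol blocks lactonisation and β-elimination and supplies the group that later steers the cyclisation.

**Step 7**
Reactants: 10 methyl (5S)-5-(tert-butyldimethylsilyloxy)-7,7-dimethyl-3-oxonon-8-enoate; 4 (S)-tert-butyl[(5-iodo-3-methylpentyl)oxy]dimethylsilane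
Product: 11 methyl (5S)-5-(tert-butyldimethylsilyloxy)-2-[(3R)-5-(tert-butyldimethylsilyloxy)-3-methylpentyl]-7,7-dimethyl-3-oxonon-8-enoate (mixture at C2 of the ester)
Conditions: Cs2CO3, DMF, rt → 40 °C
Reagents that add atoms: none
Why: Acetoacetic ester alkylation of the soft β-keto ester enolate by the primary iodide joins C9 to C11; the new C9 centre forms as a mixture that is erased in step 8.

**Step 8**
Reactants: 11 the alkylated β-keto ester
Product: 12 methyl (2Z,5S)-5-(tert-butyldimethylsilyloxy)-2-[(3R)-5-(tert-butyldimethylsilyloxy)-3-methylpentyl]-7,7-dimethyl-3-(4-toluenesulfonyloxy)nona-2,8-dienoate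
Conditions: TsCl, TMEDA, LiCl, MeCN, 0 °C
Reagents that add atoms: 4-toluenesulfonyl chloride, Cc1ccc(cc1)S(Cl)(=O)=O
Why: Chelation-controlled enol tosylation: the lithium-bridged (Z)-enolate of the β-keto ester is O-sulfonylated, so the tosyloxy group on C10 ends cis to the ester, which fixes the later (E)-geometry of C9=C10.

**Step 9**
Reactants: 12 the (Z)-enol tosylate
Product: 13 methyl (2E,5S)-5-(tert-butyldimethylsilyloxy)-2-[(3R)-5-(tert-butyldimethylsilyloxy)-3-methylpentyl]-3,7,7-trimethylnona-2,8-dienoate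
Conditions: MeZnCl, Pd(OAc)2 (cat.), SPhos (cat.), THF, 50 °C
Reagents that add atoms: methylzinc chloride, C[Zn]Cl
Why: Negishi coupling of the fully substituted enol tosylate with retention of configuration places the C20 methyl group cis to the ester and the C1 chain trans to it.

**Step 10**
Reactants: 13 the (E)-enoate
Product: 15 (3E,6S)-6-(tert-butyldimethylsilyloxy)-3-[(3R)-5-(tert-butyldimethylsilyloxy)-3-methylpentyl]-4,8,8-trimethyldeca-3,9-dien-2-one, via 2-methoxydiene 14 (not isolated)
Conditions: Cp2TiMe2, PhMe, 70 °C (dark); then oxalic acid, wet THF, 0 °C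
Reagents that add atoms: dimethyltitanocene, [CH3-].[CH3-].[Ti+4].c1cc[cH-]c1.c1cc[cH-]c1; water, O
Why: Carbonyl methylenation of the hindered ester by the titanium methylidene gives a 2-methoxydiene that mild acid protonates at its terminal carbon, so hydrolysis should deliver the methyl ketone (C7–C8) without touching the C9=C10 geometry.

**Step 11**
Reactants: 15 the dienone
Product: 16 (3E,6S,9E)-6-(tert-butyldimethylsilyloxy)-3-[(3R)-5-(tert-butyldimethylsilyloxy)-3-methylpentyl]-4,8,8-trimethyl-10-nitrodeca-3,9-dien-2-one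
Conditions: AgNO2, TEMPO, 4 Å MS, ClCH2CH2Cl, 70 °C
Reagents that add atoms: silver nitrite, [Ag+].[O-]N=O
Why: Radical nitration of the terminal alkene: NO2 adds to the CH2 terminus and TEMPO-mediated loss of hydrogen gives the (E)-nitroalkene; the quaternary C4 offers no allylic hydrogen and the electron-poor tetrasubstituted enone should not be attacked.

**Step 12**
Reactants: 16 the nitro dienone
Product: 20 (13R)-2α,15-bis(tert-butyldimethylsilyloxy)-17-norlabd-6-en-8-one, via silyloxydiene 17 (not isolated), via silyl enol ether cycloadduct 18 (not isolated), via β-nitro ketone 19 (not isolated)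
Conditions: TMSOTf, Et3N, PhMe, 0 °C; then dilution to 0.01 M, BHT, 100 °C; then K2CO3, MeOH, 0 °C → rt
Reagents that add atoms: none
Why: Soft enolisation at C7 gives the cross-conjugated 2-silyloxydiene C7=C8(OTMS)–C9=C10, which on heating undergoes a concerted, asynchronous intramolecular Diels–Alder reaction with the (E)-nitroalkene C5=C6, forming C5–C10 and C6–C7 at once; the closest known reaction type is the thermal cyclisation of (E)-1-nitrodeca-1,7,9-trienes to trans-fused nitro-octalins. Ring A closes as the six-membered tether ring (C10–C1–C2–C3–C4–C5, chair-like, the chain C1–C4 spanning diene terminus and dienophile) and ring B as the cyclohexene of the [4+2] event (C5–C6–C7–C8–C9–C10). The trans-fusion (5α-H, 10β-CH3) follows from the (E)-geometry of C9=C10 (tether outside, methyl inside) combined with the endo orientation of the nitro group, and its absolute sense from C2, whose silyloxy group sits equatorial in the chair tether to avoid a syn-pentane clash with the axial C4 and C10 methyl groups. C6 (nitro, α) is created and destroyed again, and C9 is set when methanolysis of the silyl enol ether protonates it on the face away from the angular methyl group, after which it can equilibrate next to the C8 ketone towards the equatorial side chain. The step needs endo over exo selectivity and a regiochemistry that runs against the natural polarisation of the two partners; the first rests on the secondary-orbital preference of the nitro group in a chair tether, the second on the tether itself, and high dilution suppresses bimolecular Michael addition. Base then expels nitrite from the β-nitro ketone (E1cB through the C7 enolate) to give the C6=C7 enone, so the activating group leaves without trace.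

**Step 13**
Reactants: 20 the enone
Product: 22 (13R)-2α,15-bis(tert-butyldimethylsilyloxy)-17-norlabd-7-en-8-yl trifluoromethanesulfonate, via lithium enolate 21 (not isolated)
Conditions: LiBH(s-Bu)3, THF, −78 °C; then PhNTf2, −78 → 0 °C
Reagents that add atoms: N-phenylbis(trifluoromethanesulfonimide), FC(F)(F)S(=O)(=O)N(c1ccccc1)S(=O)(=O)C(F)(F)F
Why: The bulky hydride adds 1,4 to the β-unsubstituted cyclohexenone (conjugate reduction) and the regiodefined C7–C8 enolate is trapped on oxygen, which fixes the double bond at C7=C8 without disturbing C9.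

**Step 14**
Reactants: 22 the enol triflate
Product: 23 (13R)-2α,15-bis(tert-butyldimethylsilyloxy)labd-7-ene
Conditions: MeMgBr, Fe(acac)3 (cat.), THF/NMP, −30 → 0 °C
Reagents that add atoms: methylmagnesium bromide, C[Mg]Br
Why: Iron-catalysed cross-coupling of the alkenyl triflate with a methyl Grignard reagent installs C17 on C8 with the double bond held at C7=C8.

**Step 15**
Reactants: 23 the bis-silyl ether
Product: 24 (13R)-2α-(tert-butyldimethylsilyloxy)labd-7-en-15-ol
Conditions: HF·pyridine, pyridine, THF, 0 °C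
Reagents that add atoms: none
Why: The unhindered primary silyl ether should be cleaved much faster than the secondary one under buffered fluoride conditions.

**Step 16**
Reactants: 24 the primary alcohol; 25 (E)-ferulic acid
Product: 26 (13R)-2α-(tert-butyldimethylsilyloxy)labd-7-en-15-yl (E)-3-(4-hydroxy-3-methoxyphenyl)prop-2-enoate
Conditions: PPh3, DIAD, THF, 0 °C → rt
Reagents that add atoms: none
Why: Mitsunobu esterification in which the carboxylic acid, far more acidic than the phenol, is the pronucleophile and displaces the activated primary alcohol, so no phenol protection is needed.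

**Step 17**
Reactants: 26 the silyl-protected ester
Product: 27 (2S,5S,9S,10S,13R)-2-hydroxylabd-7-en-15-yl (E)-3-(4-hydroxy-3-methoxyphenyl)prop-2-enoate (CNP0175017.1)
Conditions: HF·pyridine, THF, rt
Reagents that add atoms: none
Why: Fluoride cleavage of the remaining secondary silyl ether; the cinnamate ester, the phenol and the trisubstituted alkene should be stable to HF·pyridine.

**Compound list**
1 | (R)-citronellol | OCC[C@H](C)CCC=C(C)C | starting material
2 | (R)-tert-butyl[(3,7-dimethyloct-6-en-1-yl)oxy]dimethylsilane | CC(C)(C)[Si](C)(C)OCC[C@H](C)CCC=C(C)C | intermediate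
3 | (R)-6-(tert-butyldimethylsilyloxy)-4-methylhexanoic acid | CC(C)(C)[Si](C)(C)OCC[C@H](C)CCC(=O)O | intermediate
4 | (S)-tert-butyl[(5-iodo-3-methylpentyl)oxy]dimethylsilane | CC(C)(C)[Si](C)(C)OCC[C@H](C)CCI | intermediate
5 | methyl 3,3-dimethylpent-4-enoate | COC(=O)CC(C)(C)C=C | starting material
6 | 3,3-dimethylpent-4-enal | O=CCC(C)(C)C=C | intermediate
7 | 1-methoxy-1,3-bis(trimethylsilyloxy)buta-1,3-diene | COC(O[Si](C)(C)C)=CC(=C)O[Si](C)(C)C | starting material
8 | methyl (5S)-7,7-dimethyl-3,5-bis(trimethylsilyloxy)nona-2,8-dienoate | COC(=O)C=C(O[Si](C)(C)C)C[C@@H](O[Si](C)(C)C)CC(C)(C)C=C | intermediate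
9 | methyl (5S)-5-hydroxy-7,7-dimethyl-3-oxonon-8-enoate | COC(=O)CC(=O)C[C@@H](O)CC(C)(C)C=C | intermediate
10 | methyl (5S)-5-(tert-butyldimethylsilyloxy)-7,7-dimethyl-3-oxonon-8-enoate | COC(=O)CC(=O)C[C@@H](O[Si](C)(C)C(C)(C)C)CC(C)(C)C=C | intermediate
11 | methyl (5S)-5-(tert-butyldimethylsilyloxy)-2-[(3R)-5-(tert-butyldimethylsilyloxy)-3-methylpentyl]-7,7-dimethyl-3-oxonon-8-enoate | CC(C)(C)[Si](C)(C)OCC[C@H](C)CCC(C(=O)OC)C(=O)C[C@@H](O[Si](C)(C)C(C)(C)C)CC(C)(C)C=C | intermediate
12 | methyl (2Z,5S)-5-(tert-butyldimethylsilyloxy)-2-[(3R)-5-(tert-butyldimethylsilyloxy)-3-methylpentyl]-7,7-dimethyl-3-(4-toluenesulfonyloxy)nona-2,8-dienoate | CC(C)(C)[Si](C)(C)OCC[C@H](C)CC/C(C(=O)OC)=C(/OS(=O)(=O)c1ccc(C)cc1)C[C@@H](O[Si](C)(C)C(C)(C)C)CC(C)(C)C=C | intermediate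
13 | methyl (2E,5S)-5-(tert-butyldimethylsilyloxy)-2-[(3R)-5-(tert-butyldimethylsilyloxy)-3-methylpentyl]-3,7,7-trimethylnona-2,8-dienoate | CC(C)(C)[Si](C)(C)OCC[C@H](C)CC/C(C(=O)OC)=C(/C)C[C@@H](O[Si](C)(C)C(C)(C)C)CC(C)(C)C=C | intermediate
14 | (3E,6S)-6-(tert-butyldimethylsilyloxy)-3-[(3R)-5-(tert-butyldimethylsilyloxy)-3-methylpentyl]-2-methoxy-4,8,8-trimethyldeca-1,3,9-triene | CC(C)(C)[Si](C)(C)OCC[C@H](C)CC/C(C(=C)OC)=C(/C)C[C@@H](O[Si](C)(C)C(C)(C)C)CC(C)(C)C=C | intermediate
15 | (3E,6S)-6-(tert-butyldimethylsilyloxy)-3-[(3R)-5-(tert-butyldimethylsilyloxy)-3-methylpentyl]-4,8,8-trimethyldeca-3,9-dien-2-one | CC(C)(C)[Si](C)(C)OCC[C@H](C)CC/C(C(C)=O)=C(/C)C[C@@H](O[Si](C)(C)C(C)(C)C)CC(C)(C)C=C | intermediate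
16 | (3E,6S,9E)-6-(tert-butyldimethylsilyloxy)-3-[(3R)-5-(tert-butyldimethylsilyloxy)-3-methylpentyl]-4,8,8-trimethyl-10-nitrodeca-3,9-dien-2-one | CC(C)(C)[Si](C)(C)OCC[C@H](C)CC/C(C(C)=O)=C(/C)C[C@@H](O[Si](C)(C)C(C)(C)C)CC(C)(C)/C=C/[N+](=O)[O-] | intermediate
17 | (3E,6S,9E)-6-(tert-butyldimethylsilyloxy)-3-[(3R)-5-(tert-butyldimethylsilyloxy)-3-methylpentyl]-4,8,8-trimethyl-10-nitro-2-(trimethylsilyloxy)deca-1,3,9-triene | CC(C)(C)[Si](C)(C)OCC[C@H](C)CC/C(C(=C)O[Si](C)(C)C)=C(/C)C[C@@H](O[Si](C)(C)C(C)(C)C)CC(C)(C)/C=C/[N+](=O)[O-] | intermediate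
18 | (13R)-6α-nitro-2α,15-bis(tert-butyldimethylsilyloxy)-8-(trimethylsilyloxy)-17-norlabd-8-ene (5α-H, 10β-CH3) | CC(C)(C)[Si](C)(C)OCC[C@H](C)CCC2=C(O[Si](C)(C)C)C[C@H]([N+](=O)[O-])[C@H]3C(C)(C)C[C@H](O[Si](C)(C)C(C)(C)C)C[C@]23C | intermediate
19 | (13R)-6α-nitro-2α,15-bis(tert-butyldimethylsilyloxy)-17-norlabdan-8-one (5α-H, 9α-H, 10β-CH3) | CC(C)(C)[Si](C)(C)OCC[C@H](C)CC[C@H]2C(=O)C[C@H]([N+](=O)[O-])[C@H]3C(C)(C)C[C@H](O[Si](C)(C)C(C)(C)C)C[C@]23C | intermediate
20 | (13R)-2α,15-bis(tert-butyldimethylsilyloxy)-17-norlabd-6-en-8-one (5α-H, 9α-H, 10β-CH3) | CC(C)(C)[Si](C)(C)OCC[C@H](C)CC[C@H]2C(=O)C=C[C@H]3C(C)(C)C[C@H](O[Si](C)(C)C(C)(C)C)C[C@]23C | intermediate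
21 | lithium (13R)-2α,15-bis(tert-butyldimethylsilyloxy)-17-norlabd-7-en-8-olate | [Li+].CC(C)(C)[Si](C)(C)OCC[C@H](C)CC[C@H]2C([O-])=CC[C@H]3C(C)(C)C[C@H](O[Si](C)(C)C(C)(C)C)C[C@]23C | intermediate
22 | (13R)-2α,15-bis(tert-butyldimethylsilyloxy)-17-norlabd-7-en-8-yl trifluoromethanesulfonate | CC(C)(C)[Si](C)(C)OCC[C@H](C)CC[C@H]2C(OS(=O)(=O)C(F)(F)F)=CC[C@H]3C(C)(C)C[C@H](O[Si](C)(C)C(C)(C)C)C[C@]23C | intermediate
23 | (13R)-2α,15-bis(tert-butyldimethylsilyloxy)labd-7-ene | CC(C)(C)[Si](C)(C)OCC[C@H](C)CC[C@H]2C(C)=CC[C@H]3C(C)(C)C[C@H](O[Si](C)(C)C(C)(C)C)C[C@]23C | intermediate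
24 | (13R)-2α-(tert-butyldimethylsilyloxy)labd-7-en-15-ol | OCC[C@H](C)CC[C@H]2C(C)=CC[C@H]3C(C)(C)C[C@H](O[Si](C)(C)C(C)(C)C)C[C@]23C | intermediate
25 | (E)-ferulic acid | COc1cc(/C=C/C(=O)O)ccc1O | starting material
26 | (13R)-2α-(tert-butyldimethylsilyloxy)labd-7-en-15-yl (E)-ferulate | COc1cc(/C=C/C(=O)OCC[C@H](C)CC[C@H]2C(C)=CC[C@H]3C(C)(C)C[C@H](O[Si](C)(C)C(C)(C)C)C[C@]23C)ccc1O | intermediate
27 | (2S,5S,9S,10S,13R)-2-hydroxylabd-7-en-15-yl (E)-ferulate (2α-OH, 5α-H, 9α-H, 10β-CH3) | COc1cc(/C=C/C(=O)OCC[C@H](C)CC[C@H]2C(C)=CC[C@H]3C(C)(C)C[C@H](O)C[C@]23C)ccc1O | target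

**Totals**
Total step count: 17.
Longest linear sequence: 14 steps (steps 4–17 from methyl 3,3-dimethylpent-4-enoate; the citronellol branch, steps 1–3 and 7–17, is equally long).

**Steps most likely to fail**

Step 12. The fully substituted diene terminus may cyclise slowly, the C9=C10 geometry may scramble during silylation, or exo closure may compete and give cis-fused material. The fallback sets out from 15 and returns at 20 through a polarity-matched stepwise annulation instead of a cycloaddition. The vinyl group of 15 would be cleaved (OsO4 cat., NaIO4, 2,6-lutidine, dioxane/H2O) to the aldehyde F1. Wittig methoxymethylenation (Ph3P=CHOMe, THF) would give the methyl enol ether F2. A Me2AlCl-promoted intramolecular Mukaiyama–Michael addition of its nucleophilic carbon C5 to C10 of the enone (CH2Cl2, −78 °C, aqueous work-up) should close ring A and give the keto aldehyde F3. Aldol condensation of the C7 methyl ketone onto the C6 aldehyde (KOH, MeOH), with equilibration at C5 and C9, would close ring B and give 20.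

Step 11. The radical nitration may be slow at the neopentyl-type alkene or unselective towards the enone. The fallback sets out from 15 and returns at 16 by a carbonyl route. Oxidative cleavage as above would give the aldehyde F1; Henry addition of nitromethane (cat. KOt-Bu, THF/t-BuOH) would give the nitro alcohol F4; dehydration (MsCl, Et3N, CH2Cl2, 0 °C) would give 16.

Step 10. Methylenation of the hindered, twisted ester may be incomplete, or the acidic hydrolysis may isomerise the C9=C10 bond. The fallback sets out from 13 and returns at 15 by a redox/Grignard sequence. Reduction (i-Bu2AlH, CH2Cl2, −78 °C) would give the allylic alcohol F5; Dess–Martin oxidation would give the enal F6; MeMgBr (THF, −78 °C) would give the secondary allylic alcohol F7; a second Dess–Martin oxidation would give 15.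

**Further compounds**
F1 | step 12 | (3E,6R)-6-(tert-butyldimethylsilyloxy)-3-[(3R)-5-(tert-butyldimethylsilyloxy)-3-methylpentyl]-4,8,8-trimethyl-2-oxonon-3-en-9-al (aldehyde) | CC(C)(C)[Si](C)(C)OCC[C@H](C)CC/C(C(C)=O)=C(/C)C[C@@H](O[Si](C)(C)C(C)(C)C)CC(C)(C)C=O
F2 | step 12 | (3E,6S)-6-(tert-butyldimethylsilyloxy)-3-[(3R)-5-(tert-butyldimethylsilyloxy)-3-methylpentyl]-10-methoxy-4,8,8-trimethyldeca-3,9-dien-2-one (methyl enol ether, E/Z at C9) | CC(C)(C)[Si](C)(C)OCC[C@H](C)CC/C(C(C)=O)=C(/C)C[C@@H](O[Si](C)(C)C(C)(C)C)CC(C)(C)C=COC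
F3 | step 12 | ring A keto aldehyde: (13R)-2α,15-bis(tert-butyldimethylsilyloxy)-6,7-seco-17-norlabdan-8-on-6-al (5α-H, 10β-CH3, C9 epimers) | O=C[C@H]1C(C)(C)C[C@H](O[Si](C)(C)C(C)(C)C)C[C@]1(C)C(CC[C@@H](C)CCO[Si](C)(C)C(C)(C)C)C(C)=O
F4 | step 11 | (3E,6R)-6-(tert-butyldimethylsilyloxy)-3-[(3R)-5-(tert-butyldimethylsilyloxy)-3-methylpentyl]-9-hydroxy-4,8,8-trimethyl-10-nitrodec-3-en-2-one (nitro alcohol, C9 epimers) | CC(C)(C)[Si](C)(C)OCC[C@H](C)CC/C(C(C)=O)=C(/C)C[C@@H](O[Si](C)(C)C(C)(C)C)CC(C)(C)C(O)C[N+](=O)[O-]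
F5 | step 10 | (2E,5S)-5-(tert-butyldimethylsilyloxy)-2-[(3R)-5-(tert-butyldimethylsilyloxy)-3-methylpentyl]-3,7,7-trimethylnona-2,8-dien-1-ol (allylic alcohol) | CC(C)(C)[Si](C)(C)OCC[C@H](C)CC/C(CO)=C(/C)C[C@@H](O[Si](C)(C)C(C)(C)C)CC(C)(C)C=C
F6 | step 10 | (2E,5S)-5-(tert-butyldimethylsilyloxy)-2-[(3R)-5-(tert-butyldimethylsilyloxy)-3-methylpentyl]-3,7,7-trimethylnona-2,8-dienal (enal) | CC(C)(C)[Si](C)(C)OCC[C@H](C)CC/C(C=O)=C(/C)C[C@@H](O[Si](C)(C)C(C)(C)C)CC(C)(C)C=C
F7 | step 10 | (3E,6S)-6-(tert-butyldimethylsilyloxy)-3-[(3R)-5-(tert-butyldimethylsilyloxy)-3-methylpentyl]-4,8,8-trimethyldeca-3,9-dien-2-ol (secondary allylic alcohol, C2 epimers) | CC(C)(C)[Si](C)(C)OCC[C@H](C)CC/C(C(C)O)=C(/C)C[C@@H](O[Si](C)(C)C(C)(C)C)CC(C)(C)C=C
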